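A closed, stirred vessel at constant temperature holds Z and the catalyst L, and Z turns into E.

| flask | Z | L | time |
|---|---|---|---|
| theta | 0.400 M | 0.00400 M |  |
| eta | 0.240 M | 0.00400 M |  |
| beta | 0.400 M | 0.00200 M |  |
| alpha | 0.800 M | 0.00400 M |  |
| epsilon | 0.400 M | 6.20 × 10⁻⁴ M | 120 min |

| run | time / min | [E] / M |
|---|---|---|
| theta run | 4.8 | 0.015 |
| theta run | 9.1 | 0.012 |
| theta run | 17 | 0.027 |
| theta run | 33 | 0.060 |
| theta run | 63 | 0.121 |
| theta run | 120 | 0.206 |
| eta run | 4.8 | 0.002 |
| eta run | 9.1 | 0.013 |
| eta run | 17 | 0.021 |
| eta run | 33 | 0.046 |
| eta run | 63 | 0.062 |
| eta run | 120 | 0.129 |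
| beta run | 4.8 | 0.003 |
| beta run | 9.1 | 0.007 |
| beta run | 17 | 0.015 |
| beta run | 33 | 0.035 |
| beta run | 63 | 0.070 |
| beta run | 120 | 0.116 |
| alpha run | 4.8 | 0.021 |
| alpha run | 9.1 | 0.033 |
| alpha run | 17 | 0.073 |
| alpha run | 33 | 0.134 |
| alpha run | 63 | 0.270 |
| alpha run | 120 | 0.484 |

(readings scatter by 0.004 M)

- reaction order in [Z] at the outset, round the charge of the theta run, defined at two percent of the Z turned into E (one fixed amount of E, the same in the runs compared)
- reaction order in [L] at the outset, round the charge of the theta run, defined at two percent of the Z turned into E
- the eta run starts with 0.160 M less of Z than the theta run, and with no E. Compared where both hold the same amount of Z, once fifteen percent of what the eta run was charged with has turned into E, is the eta run faster, slower or alike (within a tenth)?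
- E in the epsilon run at 120 min, as a share of the Z charged

- Overall: Z -> E, with L as catalyst.
- Constant volume, constant temperature.
- An order is taken over about fifteen percent of the charge, up and down.

I build the flask one step at a time. First comes the main step, L turning Z into E, with a rate proportional to L and to Z. It gives order one in each, and it gives my scale its zero: at equal Z and equal L two runs then go alike, a ratio of one, whatever E they hold.

The theta run reads 0.00492 min⁻¹ as a first-order constant up to 33 min, but 0.00637 min⁻¹ from 63 min to 120 min, which is more. So I add a second step, E helping Z on to E (autocatalysis), and divide that gain by the E added between the two spans, which gives 0.0109 M⁻¹ min⁻¹. Set against what remains for L, this yields the catalyst worth of E, the amount of L that one mole of E stands in for: 0.00945, a loose reading. The rate now goes as Z times the sum of L and worth times E.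

At 2 percent turned, my order in Z stays one, and my order in L is L over that sum, 0.981. At the equal-Z point the eta run holds 0.0360 M of E and the theta run 0.196 M, so I expect the eta run to go at 0.742 of the theta rate: slower.

Last comes the fall of Z, which the integrated rate law carries. In the epsilon run, whose L counts as 0.0656 M of E, the main step by itself gives 8.20 % of the Z charged as E at 120 min, and with E helping I get 10.5 %.

The forecast says order 1.05 in Z, 0.85 in L, eta slower, and 12 % for the epsilon run, reading the runs as “mild acceleration by E, not saturation”. It differs from me on the order in L, and its figure for the epsilon run stands higher than my 10.5 %.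

The flask gives order 1.0 in Z, 0.98 in L, eta slower, and 11.4 % for the epsilon run.

    L + Z → E + L (1.200 M⁻¹ min⁻¹)
    Z + E → 2 E (0.01242 M⁻¹ min⁻¹)

The forecast's order in L stands below the flask's. At equal Z the eta run goes at 0.73 of the theta rate because of the step from Z and E to two E; without that step the ratio is 1.0, the zero of my scale, and worth had given 0.742. In the epsilon run at 120 min, the 11.4 % of E stands in, by my loose reading of worth, for 0.693 of the L charged.

The numbers in the tables are simulated with made-up constants; scatter was added.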